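**Retrosynthetic overview**

1. The last C–C bond to be made is the one between the stereogenic CH and C1 of the syringyl ring. It is formed by a nickel-hydride enantioselective hydroarylation of an 8-vinylflavonol (all phenols as benzyl ethers) with a syringyl boronic acid; this one step makes the bond, the C-methyl group and the (R) centre.
2. Enabling feature: the stereogenic carbon sits on C8 of ring A, between the C7 oxygen and O1, so it is benzylic. Written back as the inner carbon of an 8-vinyl group it is the carbon that takes nickel (η3-benzyl over C8–C7), while the terminal carbon takes the hydride and becomes the methyl.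
3. The 8-vinyl group comes from an 8-iodide. The iodine is placed on the acetophenone ortho to its only free phenol, so closing ring C through that phenol fixes the substituent at C8.
4. Ring order: rings A and B and the syringyl ring are bought as arenes (phloroacetophenone, O-benzylvanillin, 4-bromo-2,6-dimethoxyphenol). Ring C is the only ring built (Claisen–Schmidt, then Algar–Flynn–Oyamada).
5. The five benzyl ethers leave together by hydrogenolysis in the last step.

Key step: step 9

Assumption: the target centre is (R) (flavonoid C8 > syringyl C1 > CH3 > H); the sense of induction of a bis(oxazoline)–nickel catalyst on this di-ortho-oxygenated styrene cannot be derived a priori, so the ligand antipode for step 9 is fixed by a pilot run with chiral HPLC analysis. (S,S)-Bn-BOX stands for (4S,4'S)-2,2'-(propane-2,2-diyl)bis(4-benzyl-4,5-dihydro-1,3-oxazole).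

**Route**

Step 1
Reactants: 1 2,4,6-trihydroxyacetophenone
Product: 2 1-[2,4-bis(benzyloxy)-6-hydroxyphenyl]ethan-1-one
Conditions: BnBr (2.1 equiv), K2CO3 (2.2 equiv), DMF, rt to 50 °C
Reagents that add atoms: benzyl bromide, BrCc1ccccc1
Why: Williamson ether synthesis; the phenol hydrogen-bonded to the acetyl carbonyl is the least nucleophilic and should stay free, so the other two are benzylated.

Step 2
Reactants: 2 1-[2,4-bis(benzyloxy)-6-hydroxyphenyl]ethan-1-one
Product: 3 1-[4,6-bis(benzyloxy)-2-hydroxy-3-iodophenyl]ethan-1-one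
Conditions: NIS (1.05 equiv), DMF, 0 °C to rt, dark
Reagents that add atoms: N-iodosuccinimide, O=C1CCC(=O)N1I
Why: Electrophilic aromatic iodination; the position ortho to the free phenol should be favoured over the more hindered position between the two benzyloxy groups (to be confirmed by NOE of the remaining ring proton to both OCH2 groups).

Step 3
Reactants: 3 1-[4,6-bis(benzyloxy)-2-hydroxy-3-iodophenyl]ethan-1-one; 4 4-(benzyloxy)-3-methoxybenzaldehyde
Product: 5 (2E)-3-[4-(benzyloxy)-3-methoxyphenyl]-1-[4,6-bis(benzyloxy)-2-hydroxy-3-iodophenyl]prop-2-en-1-one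
Conditions: KOH (50% aq.), EtOH/THF, rt, 24–48 h
Reagents that add atoms: none
Why: Claisen–Schmidt aldol condensation of the methyl ketone with a non-enolisable aldehyde; the conjugated E-enone is the thermodynamic product.

Step 4
Reactants: 5 (2E)-3-[4-(benzyloxy)-3-methoxyphenyl]-1-[4,6-bis(benzyloxy)-2-hydroxy-3-iodophenyl]prop-2-en-1-one
Product: 7 5,7-bis(benzyloxy)-2-[4-(benzyloxy)-3-methoxyphenyl]-3-hydroxy-8-iodo-4H-chromen-4-one, via racemic trans-dihydroflavonol 6 (not isolated)
Conditions: H2O2 (30% aq.), NaOH (2 M aq.), MeOH/THF, 0 °C to rt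
Reagents that add atoms: hydrogen peroxide, OO
Why: Algar–Flynn–Oyamada reaction: the only free phenoxide closes ring C onto the enone as alkaline peroxide oxidises it, and the dihydroflavonol is dehydrogenated in the same flask; closure through the oxygen next to the iodinated carbon places iodine at C8.

Step 5
Reactants: 7 5,7-bis(benzyloxy)-2-[4-(benzyloxy)-3-methoxyphenyl]-3-hydroxy-8-iodo-4H-chromen-4-one
Product: 8 3,5,7-tris(benzyloxy)-2-[4-(benzyloxy)-3-methoxyphenyl]-8-iodo-4H-chromen-4-one
Conditions: BnBr (1.3 equiv), K2CO3 (2 equiv), DMF, 50 °C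
Reagents that add atoms: benzyl bromide, BrCc1ccccc1
Why: Williamson ether synthesis on the acidic 3-hydroxyl, which removes the chelating enol before the metal-catalysed steps.

Step 6
Reactants: 8 3,5,7-tris(benzyloxy)-2-[4-(benzyloxy)-3-methoxyphenyl]-8-iodo-4H-chromen-4-one
Product: 9 3,5,7-tris(benzyloxy)-2-[4-(benzyloxy)-3-methoxyphenyl]-8-ethenyl-4H-chromen-4-one
Conditions: CH2=CHBF3K (1.5 equiv), PdCl2(dppf) (5 mol %), Cs2CO3 (3 equiv), THF/H2O 9:1, 80 °C
Reagents that add atoms: potassium vinyltrifluoroborate, [K+].C=C[B-](F)(F)F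
Why: Suzuki–Miyaura vinylation: oxidative addition of zerovalent palladium into the C8–I bond, transmetalation from boron and reductive elimination, with the bidentate dppf ligand chosen for the di-ortho-substituted iodide.

Step 7
Reactants: 10 4-bromo-2,6-dimethoxyphenol
Product: 11 2-(benzyloxy)-5-bromo-1,3-dimethoxybenzene
Conditions: BnBr (1.2 equiv), K2CO3 (2 equiv), DMF, 60 °C
Reagents that add atoms: benzyl bromide, BrCc1ccccc1
Why: Williamson ether synthesis; the phenol is masked with the same group as the flavonol so that one final step removes all of them.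

Step 8
Reactants: 11 2-(benzyloxy)-5-bromo-1,3-dimethoxybenzene
Product: 14 [4-(benzyloxy)-3,5-dimethoxyphenyl]boronic acid, via aryllithium 12 (not isolated), via lithium aryl(triisopropoxy)borate 13 (not isolated)
Conditions: n-BuLi (1.05 equiv), THF, −78 °C; B(OiPr)3 (1.5 equiv), −78 °C to rt; 1 M HCl (aq.), rt
Reagents that add atoms: triisopropyl borate, CC(C)OB(OC(C)C)OC(C)C; water, O
Why: Bromine–lithium exchange, much faster at −78 °C than ortho-lithiation, followed by borylation of the aryllithium and hydrolysis of the borate.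

Step 9
Reactants: 9 3,5,7-tris(benzyloxy)-2-[4-(benzyloxy)-3-methoxyphenyl]-8-ethenyl-4H-chromen-4-one; 14 [4-(benzyloxy)-3,5-dimethoxyphenyl]boronic acid
Product: 15 3,5,7-tris(benzyloxy)-2-[4-(benzyloxy)-3-methoxyphenyl]-8-{(1R)-1-[4-(benzyloxy)-3,5-dimethoxyphenyl]ethyl}-4H-chromen-4-one
Conditions: Ni(cod)2 (10 mol %), (S,S)-Bn-BOX or its (R,R) antipode (12 mol %), 14 (2 equiv), MeOH/THF 1:1, 40 °C, argon
Reagents that add atoms: none
Why: Nickel-hydride-catalysed enantioselective Markovnikov hydroarylation of a vinylarene with an arylboronic acid, a known route to 1,1-diarylethanes: zerovalent nickel and methanol give a divalent nickel hydride, which inserts the 8-vinyl group with hydride to the terminal carbon (the future C-methyl) and nickel to the carbon on C8, held as an η3-benzyl across C8 and C7 of ring A; transmetalation with 14 and C–C reductive elimination then form the bond to C1 of the syringyl ring and return zerovalent nickel. No ring is closed in this step. The one stereocentre is set under catalyst control: insertion is reversible, so the two diastereomeric benzyl(aryl)nickel complexes interconvert and the C2-symmetric bis(oxazoline) ligand decides which one eliminates, the ligand antipode used being the one that delivers (R). The step needs branched over linear selectivity, secured by benzylic stabilisation from the electron-rich ring A with its C7 and O1 oxygens, and chemoselectivity for the vinyl group over the C2=C3 bond of ring C, which is tetrasubstituted and part of a vinylogous ester. Methanol supplies the new hydrogen, and the neutral, base-free medium should leave the benzyl ethers and the chromone untouched.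

Step 10
Reactants: 15 3,5,7-tris(benzyloxy)-2-[4-(benzyloxy)-3-methoxyphenyl]-8-{(1R)-1-[4-(benzyloxy)-3,5-dimethoxyphenyl]ethyl}-4H-chromen-4-one
Product: 16 3,5,7-trihydroxy-2-(4-hydroxy-3-methoxyphenyl)-8-[(1R)-1-(4-hydroxy-3,5-dimethoxyphenyl)ethyl]-4H-chromen-4-one
Conditions: H2 (1 atm), Pd/C (10 wt %), EtOAc/MeOH 1:1, rt
Reagents that add atoms: none
Why: Hydrogenolysis of the five O-benzyl ethers under neutral conditions; the diarylmethine centre and the C2=C3 bond of the chromone are not expected to react at 1 atm and rt, so the (R) configuration should be kept.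

**Compound list**

1 | 2,4,6-trihydroxyacetophenone | CC(=O)c1c(O)cc(O)cc1O | starting material
2 | 1-[2,4-bis(benzyloxy)-6-hydroxyphenyl]ethan-1-one | CC(=O)c1c(O)cc(OCc2ccccc2)cc1OCc1ccccc1 | intermediate
3 | 1-[4,6-bis(benzyloxy)-2-hydroxy-3-iodophenyl]ethan-1-one | CC(=O)c1c(O)c(I)c(OCc2ccccc2)cc1OCc1ccccc1 | intermediate
4 | 4-(benzyloxy)-3-methoxybenzaldehyde | COc1cc(C=O)ccc1OCc1ccccc1 | starting material
5 | (2E)-3-[4-(benzyloxy)-3-methoxyphenyl]-1-[4,6-bis(benzyloxy)-2-hydroxy-3-iodophenyl]prop-2-en-1-one | COc1cc(/C=C/C(=O)c2c(O)c(I)c(OCc3ccccc3)cc2OCc2ccccc2)ccc1OCc1ccccc1 | intermediate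
6 | trans-5,7-bis(benzyloxy)-2-[4-(benzyloxy)-3-methoxyphenyl]-3-hydroxy-8-iodo-2,3-dihydro-4H-chromen-4-one (racemic, one enantiomer drawn) | O=C1[C@H](O)[C@@H](c2ccc(OCc3ccccc3)c(OC)c2)Oc2c(I)c(OCc3ccccc3)cc(OCc3ccccc3)c12 | intermediate (not isolated)
7 | 5,7-bis(benzyloxy)-2-[4-(benzyloxy)-3-methoxyphenyl]-3-hydroxy-8-iodo-4H-chromen-4-one | COc1cc(-c2oc3c(I)c(OCc4ccccc4)cc(OCc4ccccc4)c3c(=O)c2O)ccc1OCc1ccccc1 | intermediate
8 | 3,5,7-tris(benzyloxy)-2-[4-(benzyloxy)-3-methoxyphenyl]-8-iodo-4H-chromen-4-one | COc1cc(-c2oc3c(I)c(OCc4ccccc4)cc(OCc4ccccc4)c3c(=O)c2OCc2ccccc2)ccc1OCc1ccccc1 | intermediate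
9 | 3,5,7-tris(benzyloxy)-2-[4-(benzyloxy)-3-methoxyphenyl]-8-ethenyl-4H-chromen-4-one | COc1cc(-c2oc3c(C=C)c(OCc4ccccc4)cc(OCc4ccccc4)c3c(=O)c2OCc2ccccc2)ccc1OCc1ccccc1 | intermediate
10 | 4-bromo-2,6-dimethoxyphenol | COc1cc(Br)cc(OC)c1O | starting material
11 | 2-(benzyloxy)-5-bromo-1,3-dimethoxybenzene | COc1cc(Br)cc(OC)c1OCc1ccccc1 | intermediate
12 | [4-(benzyloxy)-3,5-dimethoxyphenyl]lithium | [Li]c1cc(OC)c(OCc2ccccc2)c(OC)c1 | intermediate (not isolated)
13 | lithium [4-(benzyloxy)-3,5-dimethoxyphenyl]tri(propan-2-yloxy)borate | [Li+].COc1cc([B-](OC(C)C)(OC(C)C)OC(C)C)cc(OC)c1OCc1ccccc1 | intermediate (not isolated)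
14 | [4-(benzyloxy)-3,5-dimethoxyphenyl]boronic acid | COc1cc(B(O)O)cc(OC)c1OCc1ccccc1 | intermediate
15 | 3,5,7-tris(benzyloxy)-2-[4-(benzyloxy)-3-methoxyphenyl]-8-{(1R)-1-[4-(benzyloxy)-3,5-dimethoxyphenyl]ethyl}-4H-chromen-4-one | COc1cc(-c2oc3c([C@H](C)c4cc(OC)c(OCc5ccccc5)c(OC)c4)c(OCc4ccccc4)cc(OCc4ccccc4)c3c(=O)c2OCc2ccccc2)ccc1OCc1ccccc1 | intermediate
16 | 3,5,7-trihydroxy-2-(4-hydroxy-3-methoxyphenyl)-8-[(1R)-1-(4-hydroxy-3,5-dimethoxyphenyl)ethyl]-4H-chromen-4-one | COc1cc(-c2oc3c([C@H](C)c4cc(OC)c(O)c(OC)c4)c(O)cc(O)c3c(=O)c2O)ccc1O | target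

**Step count and risks**

Total step count: 10. Longest linear sequence: 8 steps (steps 1–6, 9 and 10); steps 7 and 8 make the boronic acid in a two-step branch.

Steps most likely to fail:

1. Step 9. Insertion of the hindered, di-ortho-oxygenated vinyl group into the nickel hydride may be slow, so that protodeboronation of 14, linear arylation or loss of enantioselection take over. The fallback replaces the hydride route by an activating group that is removed afterwards. It sets out from iodide 8: a Heck reaction with acrolein (Pd(OAc)2, Bu4NCl, NaHCO3, DMF, 60 °C) should give (2E)-3-{3,5,7-tris(benzyloxy)-2-[4-(benzyloxy)-3-methoxyphenyl]-4-oxo-4H-chromen-8-yl}prop-2-enal F1. Hayashi–Miyaura asymmetric 1,4-addition of boronic acid 14 ([RhCl(C2H4)2]2, one antipode of 2,5-diphenylbicyclo[2.2.2]octa-2,5-diene, KOH aq., dioxane, 30–50 °C) should give (3R)-3-[4-(benzyloxy)-3,5-dimethoxyphenyl]-3-{3,5,7-tris(benzyloxy)-2-[4-(benzyloxy)-3-methoxyphenyl]-4-oxo-4H-chromen-8-yl}propanal F2. Tsuji–Wilkinson decarbonylation (RhCl(PPh3)3, 1 equiv, toluene, 110 °C; the carbon monoxide stays on rhodium) turns the CH2CHO arm into the methyl group and comes back to the route at 15.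

2. Step 4. The phenoxide may close the five-membered ring onto the α-carbon instead, a known drift toward aurones when the chalcone carries a 6'-alkoxy group. The fallback separates ring closure from hydroxylation. It sets out from chalcone 5: oxidative cyclisation (I2 10 mol %, DMSO, 120 °C) should give 5,7-bis(benzyloxy)-2-[4-(benzyloxy)-3-methoxyphenyl]-8-iodo-4H-chromen-4-one F3. Epoxidation with dimethyldioxirane (acetone/CH2Cl2, 0 °C) should give the racemic 2,3-epoxide of that flavone F4, which is opened in the same flask with catalytic p-TsOH to the 3-hydroxyflavone, coming back at 7.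

3. Step 6. Transmetalation at the di-ortho-substituted arylpalladium iodide may be slow, so that protodeiodination or Heck-type oligomerisation of the vinyl product competes. The fallback brings in the two carbons as a linear alkyne, which is less sensitive to crowding. It sets out from iodide 8: Sonogashira coupling with ethynyltrimethylsilane (PdCl2(PPh3)2, CuI, Et3N, THF, 60 °C) should give 3,5,7-tris(benzyloxy)-2-[4-(benzyloxy)-3-methoxyphenyl]-8-[(trimethylsilyl)ethynyl]-4H-chromen-4-one F5. Desilylation (K2CO3, MeOH/THF, rt) should give 3,5,7-tris(benzyloxy)-2-[4-(benzyloxy)-3-methoxyphenyl]-8-ethynyl-4H-chromen-4-one F6. Partial hydrogenation (H2, Pd/CaCO3 poisoned with Pb(OAc)2, quinoline, EtOAc, rt) comes back at 9 with the benzyl ethers intact.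

Further compounds
F1 | step 9 | (2E)-3-{3,5,7-tris(benzyloxy)-2-[4-(benzyloxy)-3-methoxyphenyl]-4-oxo-4H-chromen-8-yl}prop-2-enal | COc1cc(-c2oc3c(/C=C/C=O)c(OCc4ccccc4)cc(OCc4ccccc4)c3c(=O)c2OCc2ccccc2)ccc1OCc1ccccc1
F2 | step 9 | (3R)-3-[4-(benzyloxy)-3,5-dimethoxyphenyl]-3-{3,5,7-tris(benzyloxy)-2-[4-(benzyloxy)-3-methoxyphenyl]-4-oxo-4H-chromen-8-yl}propanal | COc1cc(-c2oc3c([C@H](CC=O)c4cc(OC)c(OCc5ccccc5)c(OC)c4)c(OCc4ccccc4)cc(OCc4ccccc4)c3c(=O)c2OCc2ccccc2)ccc1OCc1ccccc1
F3 | step 4 | 5,7-bis(benzyloxy)-2-[4-(benzyloxy)-3-methoxyphenyl]-8-iodo-4H-chromen-4-one | COc1cc(-c2cc(=O)c3c(OCc4ccccc4)cc(OCc4ccccc4)c(I)c3o2)ccc1OCc1ccccc1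
F4 | step 4 | 2,3-epoxide of 5,7-bis(benzyloxy)-2-[4-(benzyloxy)-3-methoxyphenyl]-8-iodo-4H-chromen-4-one (racemic, one enantiomer drawn) | O=C1[C@H]2O[C@@]2(c2ccc(OCc3ccccc3)c(OC)c2)Oc2c(I)c(OCc3ccccc3)cc(OCc3ccccc3)c12
F5 | step 6 | 3,5,7-tris(benzyloxy)-2-[4-(benzyloxy)-3-methoxyphenyl]-8-[(trimethylsilyl)ethynyl]-4H-chromen-4-one | COc1cc(-c2oc3c(C#C[Si](C)(C)C)c(OCc4ccccc4)cc(OCc4ccccc4)c3c(=O)c2OCc2ccccc2)ccc1OCc1ccccc1
F6 | step 6 | 3,5,7-tris(benzyloxy)-2-[4-(benzyloxy)-3-methoxyphenyl]-8-ethynyl-4H-chromen-4-one | COc1cc(-c2oc3c(C#C)c(OCc4ccccc4)cc(OCc4ccccc4)c3c(=O)c2OCc2ccccc2)ccc1OCc1ccccc1
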